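**Retrosynthetic overview**

- The route rests on one mapping. C3 to C7 of the target, with the C6 methyl, are C6 to C2 of geraniol with its C3 methyl, and the tetrasubstituted C6–O centre of the 1,2-dioxane is a Sharpless epoxide carbon opened with inversion.
- The methyl ester is traced back to a silylated C1 alcohol. The C7–C8 bond is cut to a C7 aldehyde (from periodate cleavage of a C7,C8-diol) and a ring phosphorane made from beta-cyclocitral, whose CH2 becomes C8.
- The 1,2-dioxane is the only ring formed in the route (the cyclohexenone ring is bought). It is closed by 6-exo attack of a C3 hydroperoxide on the C6–C7 epoxide at C6.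
- The C3 hydroperoxide comes from a C3 mesylate and H2O2 with inversion. C2 and C3 come from an Evans syn aldol on the epoxy aldehyde obtained by ozonolysis of silylated (2R,3R)-epoxygeraniol.

Key step: step 9

Remark: carbons are numbered along the target chain (ester carbon C1, C2, dioxane carbons C3 to C6, tether C7 and C8, ring carbon C9). The C7=C8 double bond of step 18 is drawn E; its geometry does not matter because step 19 saturates it. Ozonide 4 is an epimer mixture at its acetal carbon.

**Route**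

Step 1
Reactants: 1 geraniol
Product: 2 (2R,3R)-2,3-epoxygeraniol
Conditions: Ti(OiPr)4 (cat.), D-(−)-diethyl tartrate (cat.), t-BuOOH, 4 Å MS, CH2Cl2, −20 °C
Reagents that add atoms: tert-butyl hydroperoxide, CC(C)(C)OO
Why: Sharpless asymmetric epoxidation touches only the allylic 2,3-alkene, and the D-(−)-tartrate ligand delivers oxygen to the face that gives the (2R,3R)-epoxide, which fixes the later C6 and C7.

Step 2
Reactants: 2 (2R,3R)-2,3-epoxygeraniol
Product: 3 (2R,3R)-2,3-epoxygeranyl tert-butyldimethylsilyl ether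
Conditions: TBSCl, imidazole, CH2Cl2, 0 °C → rt
Reagents that add atoms: tert-butyldimethylsilyl chloride, CC(C)(C)[Si](C)(C)Cl
Why: Standard silylation of the primary alcohol, which also blocks Payne rearrangement of the epoxy alcohol in the later basic steps.

Step 3
Reactants: 3 (2R,3R)-2,3-epoxygeranyl tert-butyldimethylsilyl ether
Product: 5 3-[(2R,3R)-3-(tert-butyldimethylsilyloxymethyl)-2-methyloxiran-2-yl]propanal, via ozonide 4 (not isolated)
Conditions: O3, CH2Cl2, −78 °C; then Me2S, −78 °C → rt
Reagents that add atoms: ozone, [O-][O+]=O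
Why: Ozonolysis with reductive work-up cleaves the only alkene to the aldehyde and acetone, while the epoxide and the silyl ether are inert to ozone.

Step 4
Reactants: 5 3-[(2R,3R)-3-(tert-butyldimethylsilyloxymethyl)-2-methyloxiran-2-yl]propanal; 6 (R)-4-benzyl-3-propionyl-1,3-oxazolidin-2-one
Product: 9 (R)-4-benzyl-3-[(2R,3S)-3-hydroxy-2-methyl-5-[(2R,3R)-3-(tert-butyldimethylsilyloxymethyl)-2-methyloxiran-2-yl]pentanoyl]-1,3-oxazolidin-2-one, via boron enolate 7 (not isolated), via boron aldolate 8 (not isolated)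
Conditions: 6, Bu2BOTf, iPr2NEt, CH2Cl2, 0 °C; then 5, −78 → 0 °C; then pH 7 buffer, MeOH, 30% H2O2, 0 °C
Reagents that add atoms: none
Why: Evans syn aldol, in which the (Z)-boron enolate reacts through a closed chair transition state on the face away from the benzyl group of the (R)-auxiliary to set C2 (R) and C3 (S); the amine-buffered medium and neutral work-up keep the new C3 hydroxyl from opening the epoxide.

Step 5
Reactants: 9 aldol adduct
Product: 10 (2S,3S)-2-methyl-5-[(2R,3R)-3-(tert-butyldimethylsilyloxymethyl)-2-methyloxiran-2-yl]pentane-1,3-diol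
Conditions: LiBH4, THF, H2O (1 equiv), 0 °C
Reagents that add atoms: none
Why: Reductive removal of the acyl oxazolidinone by LiBH4 gives the primary alcohol without touching C2, and the cold basic medium spares the trisubstituted epoxide.

Step 6
Reactants: 10 (2S,3S)-diol
Product: 11 (2S,3S)-1-(tert-butyldiphenylsilyloxy)-2-methyl-5-[(2R,3R)-3-(tert-butyldimethylsilyloxymethyl)-2-methyloxiran-2-yl]pentan-3-ol
Conditions: TBDPSCl, imidazole, CH2Cl2, 0 °C
Reagents that add atoms: tert-butyldiphenylsilyl chloride, CC(C)(C)[Si](Cl)(c1ccccc1)c1ccccc1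
Why: The bulky silyl chloride silylates the primary C1 hydroxyl selectively over the secondary C3 hydroxyl under basic conditions.

Step 7
Reactants: 11 C3 alcohol
Product: 12 (2S,3S)-1-(tert-butyldiphenylsilyloxy)-2-methyl-5-[(2R,3R)-3-(tert-butyldimethylsilyloxymethyl)-2-methyloxiran-2-yl]pentan-3-yl methanesulfonate
Conditions: MsCl, Et3N, CH2Cl2, 0 °C
Reagents that add atoms: methanesulfonyl chloride, CS(=O)(=O)Cl
Why: Sulfonylation of the secondary alcohol takes place at oxygen, so C3 keeps its configuration and the hydroxyl that could open the epoxide is removed.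

Step 8
Reactants: 12 C3 mesylate
Product: 13 (2S,3R)-1-(tert-butyldiphenylsilyloxy)-3-hydroperoxy-2-methyl-5-[(2R,3R)-3-(tert-butyldimethylsilyloxymethyl)-2-methyloxiran-2-yl]pentane
Conditions: H2O2 (50% aq., large excess), KOH, MeOH–THF, 0 °C → rt
Reagents that add atoms: hydrogen peroxide, OO
Why: SN2 displacement of a secondary alkyl sulfonate by hydroperoxide anion, the classical route to secondary alkyl hydroperoxides, inverts C3 to the (R) configuration of the target; the excess of H2O2 suppresses dialkyl peroxide formation, and the epoxide and silyl ethers tolerate cold dilute hydroxide.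

Step 9
Reactants: 13 C3 hydroperoxide with C6–C7 epoxide
Product: 14 (1R)-2-(tert-butyldimethylsilyloxy)-1-[(3S,6R)-6-[(2S)-1-(tert-butyldiphenylsilyloxy)propan-2-yl]-3-methyl-1,2-dioxan-3-yl]ethan-1-ol
Conditions: Amberlyst-15, CH2Cl2, 0 °C → rt
Reagents that add atoms: none
Why: The sulfonic acid resin protonates the epoxide oxygen, and the terminal oxygen of the C3 hydroperoxide attacks C6 from the face opposite the departing epoxide oxygen, so the new C6–O bond forms as the old one breaks (borderline SN2). This is the known acid-promoted intramolecular opening of epoxides by hydroperoxides that gives 1,2-dioxanes. The 1,2-dioxane closes in the 6-exo-tet mode. The C6 stereocentre is set by the (2R,3R)-epoxide through inversion, while C3 and C7 keep their configuration because their C–O bonds are not broken. The step needs attack at C6 and not at C7 (7-endo), and by the terminal and not the inner peroxide oxygen: the exo preference and the tertiary, better cation-stabilising C6 (C7 is secondary and flanked by the electron-poor CH2OSi group) point the same way, and only the terminal oxygen reaches C6 through a six-membered transition state. Non-nucleophilic CH2Cl2 and a solid acid keep solvent from competing and should leave both silyl ethers in place.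

Step 10
Reactants: 14 dioxane with C7 hydroxyl and C8 silyl ether
Product: 15 (1R)-1-[(3S,6R)-6-[(2S)-1-(tert-butyldiphenylsilyloxy)propan-2-yl]-3-methyl-1,2-dioxan-3-yl]ethane-1,2-diol
Conditions: CSA (cat.), MeOH–CH2Cl2, 0 °C
Reagents that add atoms: none
Why: Acid-catalysed methanolysis removes the primary tert-butyldimethylsilyl ether much faster than the tert-butyldiphenylsilyl ether, and the dialkyl peroxide is stable to dilute acid.

Step 11
Reactants: 15 C7,C8-diol
Product: 16 (3S,6R)-6-[(2S)-1-(tert-butyldiphenylsilyloxy)propan-2-yl]-3-methyl-1,2-dioxane-3-carbaldehyde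
Conditions: NaIO4, THF–H2O (pH 7 buffer), 0 °C → rt
Reagents that add atoms: none
Why: Periodate glycol cleavage removes C8 as formaldehyde and leaves a C7 aldehyde that cannot enolise because C6 is quaternary; the O–O bond is inert to periodate.

Step 12
Reactants: 17 beta-cyclocitral
Product: 18 beta-cyclogeraniol
Conditions: NaBH4, MeOH, 0 °C
Reagents that add atoms: none
Why: 1,2-Reduction of the hindered conjugated aldehyde by borohydride gives the allylic alcohol.

Step 13
Reactants: 18 beta-cyclogeraniol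
Product: 19 beta-cyclogeranyl acetate
Conditions: Ac2O, pyridine, DMAP (cat.), CH2Cl2, rt
Reagents that add atoms: acetic anhydride, CC(=O)OC(C)=O
Why: Acetylation protects the primary allylic alcohol and deactivates its CH2 toward the oxidant of the next step.

Step 14
Reactants: 19 beta-cyclogeranyl acetate
Product: 20 (2,6,6-trimethyl-3-oxocyclohex-1-en-1-yl)methyl acetate
Conditions: CrO3, 3,5-dimethylpyrazole, CH2Cl2, −20 °C
Reagents that add atoms: chromium trioxide, O=[Cr](=O)=O
Why: Allylic oxidation by the CrO3–pyrazole complex converts the only ring allylic methylene (next to the methyl-bearing olefin carbon) into the conjugated ketone, the acetoxymethyl and vinylic methyl C–H bonds being less reactive.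

Step 15
Reactants: 20 keto acetate
Product: 21 3-(hydroxymethyl)-2,4,4-trimethylcyclohex-2-en-1-one
Conditions: K2CO3 (cat.), MeOH, 0 °C → rt
Reagents that add atoms: none
Why: Mild transesterification removes the acetate; the cross-conjugated enolate that base could form is not aligned to expel the oxygen substituent.

Step 16
Reactants: 21 hydroxymethyl enone
Product: 22 3-(bromomethyl)-2,4,4-trimethylcyclohex-2-en-1-one
Conditions: CBr4, PPh3, CH2Cl2, 0 °C
Reagents that add atoms: tetrabromomethane, BrC(Br)(Br)Br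
Why: Appel bromination converts the primary allylic alcohol into the bromide under neutral conditions.

Step 17
Reactants: 22 bromomethyl enone
Product: 23 [(2,6,6-trimethyl-3-oxocyclohex-1-en-1-yl)methyl]triphenylphosphonium bromide
Conditions: PPh3, toluene, 80 °C; precipitated salt washed with Et2O
Reagents that add atoms: triphenylphosphine, c1ccc(cc1)P(c1ccccc1)c1ccccc1
Why: SN2 quaternisation of the phosphine by the activated primary allylic bromide, with the salt freed of PPh3 so that no phosphine meets the peroxide later.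

Step 18
Reactants: 16 C7 aldehyde; 23 ring phosphonium bromide
Product: 25 3-[(E)-2-[(3S,6R)-6-[(2S)-1-(tert-butyldiphenylsilyloxy)propan-2-yl]-3-methyl-1,2-dioxan-3-yl]ethenyl]-2,4,4-trimethylcyclohex-2-en-1-one, via ylide 24 (not isolated)
Conditions: 23, KOtBu, THF, 0 °C; then 16, rt → 50 °C
Reagents that add atoms: none
Why: Wittig olefination of the non-enolisable aldehyde with the vinylogous keto-stabilised phosphorane forms the C7=C8 bond; the neutral ylide is formed before the aldehyde is added, so the peroxide never meets free alkoxide.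

Step 19
Reactants: 25 dienone
Product: 26 3-[2-[(3R,6R)-6-[(2S)-1-(tert-butyldiphenylsilyloxy)propan-2-yl]-3-methyl-1,2-dioxan-3-yl]ethyl]-2,4,4-trimethylcyclohex-2-en-1-one
Conditions: KO2CN=NCO2K (excess, in portions), AcOH, MeOH–CH2Cl2, 0 °C → rt
Reagents that add atoms: none
Why: Diimide reduction transfers hydrogen to the disubstituted C7=C8 alkene and leaves both the O–O bond and the tetrasubstituted enone alkene untouched.

Step 20
Reactants: 26 C1 silyl ether
Product: 27 3-[2-[(3R,6R)-6-[(2S)-1-hydroxypropan-2-yl]-3-methyl-1,2-dioxan-3-yl]ethyl]-2,4,4-trimethylcyclohex-2-en-1-one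
Conditions: TBAF, AcOH (1:1), THF, 0 °C → rt
Reagents that add atoms: none
Why: Fluoride-mediated desilylation, buffered with acetic acid so that neither Kornblum–DeLaMare fragmentation of the dioxane nor enolisation of the enone is triggered.

Step 21
Reactants: 27 C1 alcohol
Product: 29 (2R)-2-[(3R,6R)-6-methyl-6-[2-(2,6,6-trimethyl-3-oxocyclohex-1-en-1-yl)ethyl]-1,2-dioxan-3-yl]propanoic acid, via aldehyde 28 (not isolated)
Conditions: TEMPO (cat.), PhI(OAc)2, MeCN–H2O (1:1), rt
Reagents that add atoms: water, O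
Why: Oxoammonium-mediated oxidation takes the primary alcohol through the aldehyde hydrate to the acid under weakly acidic conditions, which should avoid epimerisation at C2 and beta-elimination of the C3 peroxide oxygen.

Step 22
Reactants: 29 carboxylic acid
Product: 30 diacarperoxide A
Conditions: TMSCHN2, toluene–MeOH (4:1), 0 °C
Reagents that add atoms: trimethylsilyldiazomethane, C[Si](C)(C)C=[N+]=[N-]
Why: Esterification by the diazoalkane needs no base, so the beta-peroxy ester cannot undergo retro-oxa-Michael opening and C2 keeps its configuration.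

**Compound list**

1 | geraniol | CC(C)=CCC/C(C)=C/CO | starting material
2 | (2R,3R)-2,3-epoxygeraniol | CC(C)=CCC[C@@]1(C)O[C@@H]1CO | intermediate
3 | (2R,3R)-2,3-epoxygeranyl tert-butyldimethylsilyl ether | CC(C)=CCC[C@@]1(C)O[C@@H]1CO[Si](C)(C)C(C)(C)C | intermediate
4 | 1,2,4-trioxolane (secondary ozonide) of the 6,7-alkene of 3, not isolated | CC1(C)OOC(CC[C@@]2(C)O[C@@H]2CO[Si](C)(C)C(C)(C)C)O1 | intermediate
5 | 3-[(2R,3R)-3-(tert-butyldimethylsilyloxymethyl)-2-methyloxiran-2-yl]propanal | O=CCC[C@@]1(C)O[C@@H]1CO[Si](C)(C)C(C)(C)C | intermediate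
6 | (R)-4-benzyl-3-propionyl-1,3-oxazolidin-2-one | CCC(=O)N1[C@H](Cc2ccccc2)COC1=O | starting material
7 | (Z)-dibutylboron enolate of 6, not isolated | C/C=C(\OB(CCCC)CCCC)N1[C@H](Cc2ccccc2)COC1=O | intermediate
8 | O-dibutylboron aldolate of 9, not isolated | O=C(N1[C@H](Cc2ccccc2)COC1=O)[C@H](C)[C@@H](OB(CCCC)CCCC)CC[C@@]1(C)O[C@@H]1CO[Si](C)(C)C(C)(C)C | intermediate
9 | (R)-4-benzyl-3-[(2R,3S)-3-hydroxy-2-methyl-5-[(2R,3R)-3-(tert-butyldimethylsilyloxymethyl)-2-methyloxiran-2-yl]pentanoyl]-1,3-oxazolidin-2-one | O=C(N1[C@H](Cc2ccccc2)COC1=O)[C@H](C)[C@@H](O)CC[C@@]1(C)O[C@@H]1CO[Si](C)(C)C(C)(C)C | intermediate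
10 | (2S,3S)-2-methyl-5-[(2R,3R)-3-(tert-butyldimethylsilyloxymethyl)-2-methyloxiran-2-yl]pentane-1,3-diol | OC[C@H](C)[C@@H](O)CC[C@@]1(C)O[C@@H]1CO[Si](C)(C)C(C)(C)C | intermediate
11 | (2S,3S)-1-(tert-butyldiphenylsilyloxy)-2-methyl-5-[(2R,3R)-3-(tert-butyldimethylsilyloxymethyl)-2-methyloxiran-2-yl]pentan-3-ol | CC(C)(C)[Si](c1ccccc1)(c1ccccc1)OC[C@H](C)[C@@H](O)CC[C@@]1(C)O[C@@H]1CO[Si](C)(C)C(C)(C)C | intermediate
12 | (2S,3S)-1-(tert-butyldiphenylsilyloxy)-2-methyl-5-[(2R,3R)-3-(tert-butyldimethylsilyloxymethyl)-2-methyloxiran-2-yl]pentan-3-yl methanesulfonate | CC(C)(C)[Si](c1ccccc1)(c1ccccc1)OC[C@H](C)[C@@H](OS(C)(=O)=O)CC[C@@]1(C)O[C@@H]1CO[Si](C)(C)C(C)(C)C | intermediate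
13 | (2S,3R)-1-(tert-butyldiphenylsilyloxy)-3-hydroperoxy-2-methyl-5-[(2R,3R)-3-(tert-butyldimethylsilyloxymethyl)-2-methyloxiran-2-yl]pentane | CC(C)(C)[Si](c1ccccc1)(c1ccccc1)OC[C@H](C)[C@H](OO)CC[C@@]1(C)O[C@@H]1CO[Si](C)(C)C(C)(C)C | intermediate
14 | (1R)-2-(tert-butyldimethylsilyloxy)-1-[(3S,6R)-6-[(2S)-1-(tert-butyldiphenylsilyloxy)propan-2-yl]-3-methyl-1,2-dioxan-3-yl]ethan-1-ol | CC(C)(C)[Si](c1ccccc1)(c1ccccc1)OC[C@H](C)[C@H]1CC[C@@](C)([C@H](O)CO[Si](C)(C)C(C)(C)C)OO1 | intermediate
15 | (1R)-1-[(3S,6R)-6-[(2S)-1-(tert-butyldiphenylsilyloxy)propan-2-yl]-3-methyl-1,2-dioxan-3-yl]ethane-1,2-diol | CC(C)(C)[Si](c1ccccc1)(c1ccccc1)OC[C@H](C)[C@H]1CC[C@@](C)([C@H](O)CO)OO1 | intermediate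
16 | (3S,6R)-6-[(2S)-1-(tert-butyldiphenylsilyloxy)propan-2-yl]-3-methyl-1,2-dioxane-3-carbaldehyde | CC(C)(C)[Si](c1ccccc1)(c1ccccc1)OC[C@H](C)[C@H]1CC[C@@](C)(C=O)OO1 | intermediate
17 | beta-cyclocitral (2,6,6-trimethylcyclohex-1-ene-1-carbaldehyde) | CC1=C(C=O)C(C)(C)CCC1 | starting material
18 | beta-cyclogeraniol ((2,6,6-trimethylcyclohex-1-en-1-yl)methanol) | CC1=C(CO)C(C)(C)CCC1 | intermediate
19 | beta-cyclogeranyl acetate | CC(=O)OCC1=C(C)CCCC1(C)C | intermediate
20 | (2,6,6-trimethyl-3-oxocyclohex-1-en-1-yl)methyl acetate | CC(=O)OCC1=C(C)C(=O)CCC1(C)C | intermediate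
21 | 3-(hydroxymethyl)-2,4,4-trimethylcyclohex-2-en-1-one | CC1=C(CO)C(C)(C)CCC1=O | intermediate
22 | 3-(bromomethyl)-2,4,4-trimethylcyclohex-2-en-1-one | CC1=C(CBr)C(C)(C)CCC1=O | intermediate
23 | [(2,6,6-trimethyl-3-oxocyclohex-1-en-1-yl)methyl]triphenylphosphonium bromide | CC1=C(C[P+](c2ccccc2)(c2ccccc2)c2ccccc2)C(C)(C)CCC1=O.[Br-] | intermediate
24 | [(2,6,6-trimethyl-3-oxocyclohex-1-en-1-yl)methylidene]triphenylphosphorane, not isolated | CC1=C(C=P(c2ccccc2)(c2ccccc2)c2ccccc2)C(C)(C)CCC1=O | intermediate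
25 | 3-[(E)-2-[(3S,6R)-6-[(2S)-1-(tert-butyldiphenylsilyloxy)propan-2-yl]-3-methyl-1,2-dioxan-3-yl]ethenyl]-2,4,4-trimethylcyclohex-2-en-1-one | CC(C)(C)[Si](c1ccccc1)(c1ccccc1)OC[C@H](C)[C@H]1CC[C@@](C)(/C=C/C2=C(C)C(=O)CCC2(C)C)OO1 | intermediate
26 | 3-[2-[(3R,6R)-6-[(2S)-1-(tert-butyldiphenylsilyloxy)propan-2-yl]-3-methyl-1,2-dioxan-3-yl]ethyl]-2,4,4-trimethylcyclohex-2-en-1-one | CC(C)(C)[Si](c1ccccc1)(c1ccccc1)OC[C@H](C)[C@H]1CC[C@@](C)(CCC2=C(C)C(=O)CCC2(C)C)OO1 | intermediate
27 | 3-[2-[(3R,6R)-6-[(2S)-1-hydroxypropan-2-yl]-3-methyl-1,2-dioxan-3-yl]ethyl]-2,4,4-trimethylcyclohex-2-en-1-one | OC[C@H](C)[C@H]1CC[C@@](C)(CCC2=C(C)C(=O)CCC2(C)C)OO1 | intermediate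
28 | (2R)-2-[(3R,6R)-6-methyl-6-[2-(2,6,6-trimethyl-3-oxocyclohex-1-en-1-yl)ethyl]-1,2-dioxan-3-yl]propanal, not isolated | O=C[C@H](C)[C@H]1CC[C@@](C)(CCC2=C(C)C(=O)CCC2(C)C)OO1 | intermediate
29 | (2R)-2-[(3R,6R)-6-methyl-6-[2-(2,6,6-trimethyl-3-oxocyclohex-1-en-1-yl)ethyl]-1,2-dioxan-3-yl]propanoic acid | OC(=O)[C@H](C)[C@H]1CC[C@@](C)(CCC2=C(C)C(=O)CCC2(C)C)OO1 | intermediate
30 | diacarperoxide A, methyl (2R)-2-[(3R,6R)-6-methyl-6-[2-(2,6,6-trimethyl-3-oxocyclohex-1-en-1-yl)ethyl]-1,2-dioxan-3-yl]propanoate | COC(=O)[C@H](C)[C@H]1CC[C@@](C)(CCC2=C(C)C(=O)CCC2(C)C)OO1 | target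

**Step count and risks**

Total step count: 22 (steps 1 to 11 on the geraniol line, steps 12 to 17 on the ring fragment, steps 18 to 22 after the union).
Longest linear sequence: 16 steps (steps 1 to 11, then 18 to 22).

The three steps most likely to fail:

Step 8. Substitution at the beta-branched secondary carbon may be slow, so that E2 elimination of the sulfonate, hydroxide attack at silicon and over-alkylation to a dialkyl peroxide overtake it. The fallback sets out from mesylate 12 and uses a mono-protected peroxide nucleophile in a hydroxide-poor dipolar aprotic medium. Alkylation of 2-methoxypropan-2-yl hydroperoxide (CsOH·H2O, DMF, 0 °C → rt) should give, with inversion at C3, the perketal (2S,3R)-1-(tert-butyldiphenylsilyloxy)-3-[(2-methoxypropan-2-yl)peroxy]-2-methyl-5-[(2R,3R)-3-(tert-butyldimethylsilyloxymethyl)-2-methyloxiran-2-yl]pentane F1. Brief hydrolysis of the peroxyketal (AcOH–THF–H2O, 0 °C) releases the hydroperoxide, and the route is rejoined at compound 13.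

Step 9. Acid activation may divert into 7-endo attack at C7, into hydride-shift (Meinwald-type) rearrangement of the epoxide, or into acid-induced fragmentation of the secondary hydroperoxide. The fallback sets out from mesylate 12 and exchanges the roles of the two carbons, using two known operations. Perhydrolysis of the epoxide at the tertiary C6 with ethereal H2O2 and catalytic phosphomolybdic acid H3PMo12O40 (inversion at C6) should give (2S,3S,6S,7R)-8-(tert-butyldimethylsilyloxy)-1-(tert-butyldiphenylsilyloxy)-6-hydroperoxy-7-hydroxy-2,6-dimethyloctan-3-yl methanesulfonate F2. KOtBu with 18-crown-6 (THF, 0 °C) then closes the ring by intramolecular 6-exo-tet SN2 displacement of the C3 mesylate by the hydroperoxide, with inversion at C3. Both inversions lead to the same configuration, and the route is rejoined at compound 14.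

Step 18. Addition of the stabilised, sterically shielded phosphorane to the alpha-quaternary aldehyde may be too slow, and prolonged heating would erode the peroxide. The fallback sets out from bromide 22 and replaces the neutral ylide by an anionic phosphonate. Arbuzov reaction with P(OEt)3 (neat, 120 °C) gives diethyl [(2,6,6-trimethyl-3-oxocyclohex-1-en-1-yl)methyl]phosphonate F3. Deprotonation with NaH (THF, 0 °C) gives the sodium salt of the phosphonate carbanion F4, which is more nucleophilic and less encumbered at phosphorus. It should add to aldehyde 16 at 0 °C in a Horner–Wadsworth–Emmons olefination, and the route is rejoined at compound 25.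

**Further compounds**

F1 | step 8 | (2S,3R)-1-(tert-butyldiphenylsilyloxy)-3-[(2-methoxypropan-2-yl)peroxy]-2-methyl-5-[(2R,3R)-3-(tert-butyldimethylsilyloxymethyl)-2-methyloxiran-2-yl]pentane | CC(C)(C)[Si](c1ccccc1)(c1ccccc1)OC[C@H](C)[C@H](OOC(C)(C)OC)CC[C@@]1(C)O[C@@H]1CO[Si](C)(C)C(C)(C)C
F2 | step 9 | (2S,3S,6S,7R)-8-(tert-butyldimethylsilyloxy)-1-(tert-butyldiphenylsilyloxy)-6-hydroperoxy-7-hydroxy-2,6-dimethyloctan-3-yl methanesulfonate | CC(C)(C)[Si](c1ccccc1)(c1ccccc1)OC[C@H](C)[C@@H](OS(C)(=O)=O)CC[C@](C)(OO)[C@H](O)CO[Si](C)(C)C(C)(C)C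
F3 | step 18 | diethyl [(2,6,6-trimethyl-3-oxocyclohex-1-en-1-yl)methyl]phosphonate | CCOP(=O)(CC1=C(C)C(=O)CCC1(C)C)OCC
F4 | step 18 | sodium salt of the carbanion of diethyl [(2,6,6-trimethyl-3-oxocyclohex-1-en-1-yl)methyl]phosphonate | CCOP(=O)(OCC)[CH-]C1=C(C)C(=O)CCC1(C)C.[Na+]
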